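The earlier runs and the new flask were generated by integration for an exercise.

A small charge shows the flask with little product in it: the autumn run, with the E of the midnight run but less Q and X, holds 0.012 M of L at 76 s, which is 4.00 times the scatter, while the midnight run holds 0.438 M.

| setting | midnight | autumn | winter | summer |
|---|---|---|---|---|
| Q | 1.00 M | 0.400 M | 1.00 M | 1.00 M |
| X | 0.800 M | 0.200 M | 0.800 M | 0.800 M |
| E | 0.0100 M | 0.0100 M | 0.0150 M | 0.0100 M |
| time |  |  |  | 300 s |

| midnight run: time / s | midnight run: [L] / M | autumn run: time / s | autumn run: [L] / M | winter run: time / s | winter run: [L] / M |
|---|---|---|---|---|---|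
| 5.8 | 0.011 | 5.8 | 0.002 | 5.8 | 0.031 |
| 18 | 0.055 | 18 | 0.001 | 18 | 0.122 |
| 34 | 0.138 | 34 | 0.011 | 34 | 0.253 |
| 53 | 0.276 | 53 | 0.015 | 53 | 0.416 |
| 76 | 0.438 | 76 | 0.012 | 76 | 0.550 |

(each reading ± 0.003 M)

- Overall: Q + X -> L, with E as catalyst.
- Constant volume, constant temperature.
- "The second partner" is X.
- An order is taken over about fifteen percent of the charge, up and down.

- reaction order in [E] at the outset, round the charge of the midnight run, defined at two percent of the Q turned into L
- the autumn run starts with 0.600 M less of Q and of X than the midnight run, and with no L. Compared where both hold the same amount of Q, once fifteen percent of what the autumn run was charged with has turned into L, is the autumn run faster, slower or alike (within a tenth)?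
- L in the summer run at 300 s, as a share of the Q charged

The midnight run speeds up while Q and X fall. Its rate divided by c_Q c_X is 0.0154 /M/s between the third and fourth readings and 0.0247 /M/s between the last two, so it climbs with c_L, with slope b of 0.0619 /M²/s. Run back to zero L, that line leaves a term a of 0.00264 /M/s. The autumn run, with 0.012 M of L at its last reading, reads 0.00262 /M/s from its last two readings, which is a check from a different flask. The rate then reads c_Q c_X (a + b c_L), a case of autocatalysis.

The quantity to carry is the crossover amount, the c_L at which the term in L equals the term a, which is a over b: 0.0423 M. The midnight run has passed it by 18 s, and the autumn run still stands below it at 76 s.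

Where the autumn run has made 0.0600 M, the midnight run, holding the same Q, has made 0.660 M. The charges differ by 0.600 M in both Q and X and hold the same E, so c_Q and c_X are equal there and the rates stand as the crossover amount plus c_L in each flask. That gives 0.146, so this reckoning has the autumn run slower.

The winter run's first readings give it a crossover of 0.104 M, taking b from the midnight run. At 0.0200 M of L the winter rate over the midnight rate is then 1.99, which over the step in E means an order near 1.70.

The forecast differs on the order. It gives 1.35, on the ground that “the E path carries about two-thirds of the rate”. It agrees on slower and puts the summer run, a repeat of the midnight charge, at 78%, under the 80.0% that the charge of X, the limiting reagent, allows.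

The flask gives an order of 1.7, slower, and 78.2%.

    2 E ⇌ E2, settled at all times (90.60 /M)
    E2 + Q + X → L + E2 (2.300 /M²/s)
    E + Gu → Ek
    Q + X + L → 2 L (0.06270 /M²/s)

The crossover amount carries over: the autumn-to-midnight rate ratio stands at 0.14 against 0.146 reckoned, and on the second flask the winter-to-midnight ratio stands at 1.9 against 1.99. The order in the flask exceeds the forecast's. Gu takes 0.00436 M of E at once, leaving 0.00564 M outside Ek, E2 counted as its E, in the midnight run and 0.0106 M in the winter run. The same charge without that reaction has an order of 1.1, not 1.7.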